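**Plan**
1. Ring labels: A is the 1,2,4-trisubstituted phenol ring, B the para-phenylene, C the 1,2,3-trisubstituted phenol ring, D the meta-phenylene. Both free OH groups travel as methyl ethers.
2. First cut: the bond between the ether oxygen on the middle carbon (C2) of ring C and ring D. The ring D carbon bonded to this oxygen lies para to an unsubstituted CH next to the ring D ethano arm. A nitro group placed on that CH makes the carbon an SNAr site (F as leaving group) and can later be exchanged for H.
3. Further cuts: the A–D and B–C ethano bridges (benzylic Wittig olefination, then saturation) and the bond from the ring A oxygen to ring B (SNAr on 4-fluorobenzaldehyde).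
4. Forward: A + B, then C (Wittig, H2), then the fluoronitro ring D (Wittig, diimide). The ring C phenol is unmasked and the only new ring, the 18-membered macrocycle, closes by O–C(ring D) bond formation. NO2 → NH2 → H and double O-demethylation follow.
5. Stereochemistry: the target has no stereocentre and no non-aromatic double bond, so nothing has to be set. The stilbene E/Z mixtures vanish on saturation.

Key step: step 12

Assumption: both Wittig olefinations are expected to give E/Z mixtures; since each double bond is saturated afterwards, the stilbenes are named and drawn without alkene geometry.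

Step 1
Reactants: 1 o-vanillin (2-hydroxy-3-methoxybenzaldehyde)
Product: 2 2-isopropoxy-3-methoxybenzaldehyde
Conditions: 2-bromopropane, K2CO3, DMF, 70 °C
Reagents that add atoms: 2-bromopropane, CC(C)Br
Why: Williamson etherification of the acidic ortho-formyl phenol should be straightforward, and the isopropyl ether is chosen because it withstands base, hydride, hydrogenation, PPh3·HBr and diimide yet can later be cleaved by BCl3 beside methyl ethers and a nitro group.

Step 2
Reactants: 2 2-isopropoxy-3-methoxybenzaldehyde
Product: 3 (2-isopropoxy-3-methoxyphenyl)methanol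
Conditions: NaBH4, MeOH, 0 °C
Reagents that add atoms: none
Why: Borohydride reduction of an aromatic aldehyde to the benzylic alcohol touches neither aryl ether.

Step 3
Reactants: 3 (2-isopropoxy-3-methoxyphenyl)methanol
Product: 4 (2-isopropoxy-3-methoxybenzyl)triphenylphosphonium bromide
Conditions: PPh3·HBr, MeCN, reflux
Reagents that add atoms: triphenylphosphine hydrobromide, [Br-].c1ccc(cc1)[PH+](c1ccccc1)c1ccccc1
Why: Direct phosphonium salt formation from an electron-rich benzylic alcohol runs through acid-assisted loss of water and capture by the phosphine, and the acid is too weak to cleave the aryl ethers.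

Step 4
Reactants: 5 methyl isovanillate (methyl 3-hydroxy-4-methoxybenzoate); 6 4-fluorobenzaldehyde
Product: 7 methyl 3-(4-formylphenoxy)-4-methoxybenzoate
Conditions: K2CO3, DMF, 130 °C
Reagents that add atoms: none
Why: Intermolecular SNAr etherification with the para formyl group activating the fluoride is standard for this pair of rings, and keeping the ring A carbonyl at the ester level leaves a single aldehyde for the next olefination, so no acetal is needed.

Step 5
Reactants: 4 (2-isopropoxy-3-methoxybenzyl)triphenylphosphonium bromide; 7 methyl 3-(4-formylphenoxy)-4-methoxybenzoate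
Product: 9 methyl 3-{4-[2-(2-isopropoxy-3-methoxyphenyl)ethenyl]phenoxy}-4-methoxybenzoate (E/Z mixture), via ring C benzylidene ylide 8 (not isolated)
Conditions: K2CO3, 18-crown-6 (cat.), CH2Cl2, reflux
Reagents that add atoms: none
Why: Wittig olefination of a semi-stabilised benzylic ylide under solid–liquid phase-transfer conditions is the standard stilbene construction for bisbibenzyls and is mild enough for the methyl ester.

Step 6
Reactants: 9 methyl 3-{4-[2-(2-isopropoxy-3-methoxyphenyl)ethenyl]phenoxy}-4-methoxybenzoate (E/Z mixture)
Product: 10 methyl 3-{4-[2-(2-isopropoxy-3-methoxyphenyl)ethyl]phenoxy}-4-methoxybenzoate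
Conditions: H2 (1 atm), Pd/C, EtOAc, rt
Reagents that add atoms: none
Why: Heterogeneous catalytic hydrogenation should merge both alkene isomers into one bibenzyl with ester and ethers inert, and it is placed before any nitro group or activated fluoride is present.

Step 7
Reactants: 10 methyl 3-{4-[2-(2-isopropoxy-3-methoxyphenyl)ethyl]phenoxy}-4-methoxybenzoate
Product: 11 (3-{4-[2-(2-isopropoxy-3-methoxyphenyl)ethyl]phenoxy}-4-methoxyphenyl)methanol
Conditions: LiAlH4, THF, 0 °C
Reagents that add atoms: none
Why: Hydride reduction of the benzoate to the benzylic alcohol by LiAlH4 meets no other reducible group.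

Step 8
Reactants: 11 (3-{4-[2-(2-isopropoxy-3-methoxyphenyl)ethyl]phenoxy}-4-methoxyphenyl)methanol
Product: 12 (3-{4-[2-(2-isopropoxy-3-methoxyphenyl)ethyl]phenoxy}-4-methoxybenzyl)triphenylphosphonium bromide
Conditions: PPh3·HBr, MeCN, reflux
Reagents that add atoms: triphenylphosphine hydrobromide, [Br-].c1ccc(cc1)[PH+](c1ccccc1)c1ccccc1
Why: The para-methoxybenzylic alcohol ionises easily, so phosphonium salt formation with PPh3·HBr should be fast and leave the isopropyl and methyl ethers intact.

Step 9
Reactants: 12 (3-{4-[2-(2-isopropoxy-3-methoxyphenyl)ethyl]phenoxy}-4-methoxybenzyl)triphenylphosphonium bromide; 13 5-fluoro-2-nitrobenzaldehyde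
Product: 15 4-fluoro-2-[2-(3-{4-[2-(2-isopropoxy-3-methoxyphenyl)ethyl]phenoxy}-4-methoxyphenyl)ethenyl]-1-nitrobenzene (open-chain nitrostilbene; E/Z mixture), via ring A benzylidene ylide 14 (not isolated)
Conditions: K2CO3, 18-crown-6 (cat.), CH2Cl2, rt
Reagents that add atoms: none
Why: In this Wittig olefination the strongly electrophilic ortho-nitrobenzaldehyde should capture ylide 14 at room temperature, and with no oxygen or nitrogen nucleophile present in CH2Cl2 the activated C–F bond is expected to survive.

Step 10
Reactants: 15 open-chain nitrostilbene (E/Z mixture)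
Product: 16 4-fluoro-2-[2-(3-{4-[2-(2-isopropoxy-3-methoxyphenyl)ethyl]phenoxy}-4-methoxyphenyl)ethyl]-1-nitrobenzene (isopropyl-protected seco compound)
Conditions: TsNHNH2 (excess, in portions), NaOAc, DME/H2O, reflux
Reagents that add atoms: none
Why: Diimide reduction transfers H2 in a concerted way only to the nonpolar C=C bond, so the nitro group and the C–F bond, which catalytic hydrogenation or hydride reagents would endanger, should remain.

Step 11
Reactants: 16 isopropyl-protected seco compound
Product: 17 2-[2-(4-{5-[2-(5-fluoro-2-nitrophenyl)ethyl]-2-methoxyphenoxy}phenyl)ethyl]-6-methoxyphenol (seco phenol)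
Conditions: BCl3, CH2Cl2, −78 → 0 °C; then H2O
Reagents that add atoms: none
Why: In this Lewis acid ether cleavage the secondary isopropyl group leaves the BCl3-complexed oxygen far more readily than methyl, a selectivity well established for isopropyl guaiacyl ethers, and nitro and fluoride are inert to BCl3 at low temperature.

Step 12
Reactants: 17 seco phenol
Product: 20 nitro marchantin C dimethyl ether (nitro on ring D para to the new ether oxygen), via potassium phenoxide 18 (not isolated), via Meisenheimer anion 19 (not isolated)
Conditions: K2CO3, 4 Å MS, DMF (final 2 mM, 17 added by syringe pump), Ar, 80 °C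
Reagents that add atoms: none
Why: K2CO3 turns the only free OH into phenoxide 18, whose oxygen adds to the fluorine-bearing carbon of ring D to give Meisenheimer anion 19 with the charge taken up by the para nitro group, and expulsion of fluoride restores the arene (addition–elimination SNAr). The closest known reaction type is the nitro-activated intramolecular SNAr macroetherification used for cyclic diaryl ethers of medium and large ring size. The one ring formed is the 18-membered macrocycle, closed end to end because the ring C oxygen and the ring D C–F carbon are the two termini of the open C–B–A–D chain. No stereocentre appears in the product; the sp3 carbon of 19 is transient. Chemoselectivity is secured because every other oxygen is an ether and the only C–F bond lies para to NO2, and ring closure is favoured over chain growth by pseudo-high dilution. Since the bond forms by attack on a flat, unhindered sp2 carbon with no metal bound to oxygen, the two ortho substituents of the phenoxide should slow the reaction only moderately.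

Step 13
Reactants: 20 nitro marchantin C dimethyl ether
Product: 21 amino marchantin C dimethyl ether (NH2 in place of NO2)
Conditions: H2 (1 atm), Pd/C, THF/MeOH, rt
Reagents that add atoms: none
Why: Catalytic hydrogenation of a nitroarene to the aniline is reliable, and nothing else in the macrocycle (diaryl ethers, methyl ethers, saturated bridges) is reducible.

Step 14
Reactants: 21 amino marchantin C dimethyl ether
Product: 23 marchantin C dimethyl ether, via diazonium chloride 22 (not isolated)
Conditions: NaNO2, aq. HCl, THF, 0 °C; then 50% aq. H3PO2 (large excess), Cu2O (cat.), 0 °C → rt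
Reagents that add atoms: none
Why: Diazotisation followed by hypophosphorous acid reduction (reductive deamination, a radical chain started by Cu2O) replaces the diazonium group by H, the large excess of H-donor being meant to outrun any attack of the aryl radical on ring A.

Step 15
Reactants: 23 marchantin C dimethyl ether
Product: 24 marchantin C
Conditions: BBr3, CH2Cl2, −78 °C → rt; then H2O
Reagents that add atoms: none
Why: BBr3 cleavage of aryl methyl ethers frees both phenols, while the diaryl ether bonds, which offer no sp3 carbon to bromide, stay intact.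

**Compound list**
1 | o-vanillin | COc1cccc(C=O)c1O | starting material
2 | 2-isopropoxy-3-methoxybenzaldehyde | COc1cccc(C=O)c1OC(C)C | intermediate
3 | (2-isopropoxy-3-methoxyphenyl)methanol | COc1cccc(CO)c1OC(C)C | intermediate
4 | (2-isopropoxy-3-methoxybenzyl)triphenylphosphonium bromide | COc1cccc(C[P+](c2ccccc2)(c2ccccc2)c2ccccc2)c1OC(C)C.[Br-] | intermediate
5 | methyl isovanillate | COC(=O)c1ccc(OC)c(O)c1 | starting material
6 | 4-fluorobenzaldehyde | O=Cc1ccc(F)cc1 | starting material
7 | methyl 3-(4-formylphenoxy)-4-methoxybenzoate | COC(=O)c1ccc(OC)c(Oc2ccc(C=O)cc2)c1 | intermediate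
8 | ring C benzylidene ylide (formed in the flask) | COc1cccc(C=P(c2ccccc2)(c2ccccc2)c2ccccc2)c1OC(C)C | intermediate
9 | methyl 3-{4-[2-(2-isopropoxy-3-methoxyphenyl)ethenyl]phenoxy}-4-methoxybenzoate (E/Z mixture) | COC(=O)c1ccc(OC)c(Oc2ccc(C=Cc3cccc(OC)c3OC(C)C)cc2)c1 | intermediate
10 | methyl 3-{4-[2-(2-isopropoxy-3-methoxyphenyl)ethyl]phenoxy}-4-methoxybenzoate | COC(=O)c1ccc(OC)c(Oc2ccc(CCc3cccc(OC)c3OC(C)C)cc2)c1 | intermediate
11 | (3-{4-[2-(2-isopropoxy-3-methoxyphenyl)ethyl]phenoxy}-4-methoxyphenyl)methanol | OCc1ccc(OC)c(Oc2ccc(CCc3cccc(OC)c3OC(C)C)cc2)c1 | intermediate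
12 | (3-{4-[2-(2-isopropoxy-3-methoxyphenyl)ethyl]phenoxy}-4-methoxybenzyl)triphenylphosphonium bromide | [Br-].COc1ccc(C[P+](c2ccccc2)(c2ccccc2)c2ccccc2)cc1Oc1ccc(CCc2cccc(OC)c2OC(C)C)cc1 | intermediate
13 | 5-fluoro-2-nitrobenzaldehyde | O=Cc1cc(F)ccc1[N+](=O)[O-] | starting material
14 | ring A benzylidene ylide (formed in the flask) | COc1ccc(C=P(c2ccccc2)(c2ccccc2)c2ccccc2)cc1Oc1ccc(CCc2cccc(OC)c2OC(C)C)cc1 | intermediate
15 | open-chain nitrostilbene (E/Z mixture) | COc1ccc(C=Cc2cc(F)ccc2[N+](=O)[O-])cc1Oc1ccc(CCc2cccc(OC)c2OC(C)C)cc1 | intermediate
16 | isopropyl-protected seco compound | COc1ccc(CCc2cc(F)ccc2[N+](=O)[O-])cc1Oc1ccc(CCc2cccc(OC)c2OC(C)C)cc1 | intermediate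
17 | seco phenol | Oc1c(OC)cccc1CCc1ccc(cc1)Oc1cc(ccc1OC)CCc1cc(F)ccc1[N+](=O)[O-] | intermediate
18 | potassium phenoxide of 17 (formed in the flask) | [K+].[O-]c1c(OC)cccc1CCc1ccc(cc1)Oc1cc(ccc1OC)CCc1cc(F)ccc1[N+](=O)[O-] | intermediate
19 | macrocyclic Meisenheimer anion, potassium salt (formed in the flask; transient sp3 carbon racemic) | [K+].COc1ccc2cc1Oc1ccc(cc1)CCc1cccc(OC)c1OC1(F)C=CC(=[N+]([O-])[O-])C(=C1)CC2 | intermediate
20 | nitro marchantin C dimethyl ether | COc1ccc2cc1Oc1ccc(cc1)CCc1cccc(OC)c1Oc1ccc([N+](=O)[O-])c(c1)CC2 | intermediate
21 | amino marchantin C dimethyl ether | COc1ccc2cc1Oc1ccc(cc1)CCc1cccc(OC)c1Oc1ccc(N)c(c1)CC2 | intermediate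
22 | macrocyclic diazonium chloride (formed in the flask) | [Cl-].COc1ccc2cc1Oc1ccc(cc1)CCc1cccc(OC)c1Oc1ccc([N+]#N)c(c1)CC2 | intermediate
23 | marchantin C dimethyl ether | COc1ccc2cc1Oc1ccc(cc1)CCc1cccc(OC)c1Oc1cccc(c1)CC2 | intermediate
24 | marchantin C | Oc1ccc2cc1Oc1ccc(cc1)CCc1cccc(O)c1Oc1cccc(c1)CC2 | target

**Step count**
- Total steps: 15.
- Longest linear sequence: 14 steps (from 1 through steps 1–3 and 5–15).

**Steps most likely to fail**

**Step 12 (macrocyclisation).**
- Risks: chain growth by intermolecular etherification may outrun ring closure. Addition of the doubly ortho-substituted phenoxide may be too slow at temperatures at which DMF stays intact. Deprotonation of the CH2 group next to the nitroarene may consume material.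
- Fallback: the same O–C(ring D) bond is closed by copper catalysis instead of addition–elimination, with no activating group at all. It sets out from phosphonium salt 12. Wittig olefination with commercial 3-bromobenzaldehyde (O=Cc1cccc(Br)c1; K2CO3, 18-crown-6, CH2Cl2) should give the open-chain bromostilbene F1. Diimide (TsNHNH2, NaOAc, DME/H2O) should then give the bromobibenzyl F2, and BCl3 the bromo seco phenol F3. Intramolecular Ullmann etherification (CuI, picolinic acid, K3PO4, DMSO, 5 mM, 90 °C), a ligand system developed for hindered phenols, would close the ring. The fallback comes back to the route at dimethyl ether 23, so steps 13 and 14 fall away.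

**Step 10 (diimide reduction).**
- Risks: saturation of the hindered, electron-poor stilbene may stall. Long heating may allow attack of sulfinate or hydrazide on the activated C–F bond.
- Fallback: the double bond is kept until the nitro group has to be reduced anyway. It sets out from nitrostilbene 15. BCl3 should give the stilbene seco phenol F4. K2CO3 in DMF under high dilution should close the same O–C bond to give the macrocyclic nitrostilbene F5, both alkene isomers being carried on. H2 over Pd/C would then saturate the alkene and reduce the nitro group in one operation. The fallback comes back at aniline 21, so no chemoselective alkene reduction is needed.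

**Step 14 (deamination).**
- Risks: diazotisation of the lipophilic amine in aqueous acid may be incomplete. The diazonium ion may be captured by water. Pschorr-type cyclisation of the aryl radical onto ring A across the ethano bridge may compete with hydrogen transfer.
- Fallback: the nitro group is removed directly, with no diazonium stage. It sets out from nitro macrocycle 20. Palladium-catalysed reductive denitration is used (Pd(acac)2, BrettPhos, K3PO4, 2-propanol, 1,4-dioxane, 130 °C). Zerovalent palladium inserts into the aryl–NO2 bond and 2-propanol supplies the hydride. The fallback comes back at dimethyl ether 23 and replaces steps 13 and 14. It makes no compound outside the list (entry F0).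

**Further compounds**
F1 | step 12 | open-chain bromostilbene, 1-bromo-3-[2-(3-{4-[2-(2-isopropoxy-3-methoxyphenyl)ethyl]phenoxy}-4-methoxyphenyl)ethenyl]benzene (E/Z mixture) | COc1ccc(C=Cc2cccc(Br)c2)cc1Oc1ccc(CCc2cccc(OC)c2OC(C)C)cc1
F2 | step 12 | bromobibenzyl, 1-bromo-3-[2-(3-{4-[2-(2-isopropoxy-3-methoxyphenyl)ethyl]phenoxy}-4-methoxyphenyl)ethyl]benzene | COc1ccc(CCc2cccc(Br)c2)cc1Oc1ccc(CCc2cccc(OC)c2OC(C)C)cc1
F3 | step 12 | bromo seco phenol, 2-[2-(4-{5-[2-(3-bromophenyl)ethyl]-2-methoxyphenoxy}phenyl)ethyl]-6-methoxyphenol | COc1ccc(CCc2cccc(Br)c2)cc1Oc1ccc(CCc2cccc(OC)c2O)cc1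
F4 | step 10 | stilbene seco phenol, 2-[2-(4-{5-[2-(5-fluoro-2-nitrophenyl)ethenyl]-2-methoxyphenoxy}phenyl)ethyl]-6-methoxyphenol (E/Z mixture) | COc1ccc(C=Cc2cc(F)ccc2[N+](=O)[O-])cc1Oc1ccc(CCc2cccc(OC)c2O)cc1
F5 | step 10 | macrocyclic nitrostilbene, the A–D bridge dehydro analogue of 20 (E/Z mixture) | COc1ccc2cc1Oc1ccc(cc1)CCc1cccc(OC)c1Oc1ccc([N+](=O)[O-])c(c1)C=C2
F0 | step 14 | none | none
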